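Readings and results come from a simulation with made-up constants, and the scatter is random.

In the dusk run [target] falls from 28.4% at 3.00 h to 3.5% at 8.00 h. The noon run, at twice the charge, reads 28.5% at 3.00 h, the same percentage of its charge, so I treat the loss as first-order. From the dusk fall I take the target loss constant, the logarithmic slope of the target's tail, 0.419 h⁻¹, a half-life of 1.66 h.

| flask | starting material | remark | time |
|---|---|---|---|
| dusk | 0.30 M | run made earlier |  |
| noon | 0.60 M | run made earlier |  |
| west | 0.30 M | everything together in a closed stirred flask, run for 20 h | 20 h |
| south | 0.30 M | a single well-mixed tank run continuously and read at steady state, 20 h in it on average |  |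

- dusk (time / h: target / %, side product / %): 1.00: 42.6, 0.4; 3.00: 28.4, 0.8; 6.00: 8.1, 1.1; 8.00: 3.5, 0.9; 12.0: 0.2, 0.7
- noon (time / h: target / %, side product / %): 0.833: 41.0, 0.4; 1.50: 43.7, 0.7; 2.50: 33.6, 0.9; 3.00: 28.5, 1.4; 4.00: 19.0, 1.7

(standard deviation of a reading: 0.3 percentage points)

- a species is counted by the starting material in it: one side product counts as two
- the stated concentrations are those of everything mixed, before any reaction; amounts are the same in each set-up
- what was read earlier has a scatter of 0.3 percentage points, one standard deviation
- the earlier runs were made in a closed, stirred flask
- the share counts what is present at the end, not what went on to other products

- the set-up with the highest share of target in all that became target or side product, at the outlet or at the end ("none" if the first two lie within 2 percentage points) (west / south / none)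
- share of target in all that became target or side product, at the outlet or at the end, west
- share of target in all that became target or side product, at the outlet or at the end, south

That half-life is short against 20 h, so in the closed flask west the surviving fraction is about 0.0231%. The tank south holds fluid of all ages and passes one part in one plus the constant times the mean residence time, 10.7%, far more than west. Against the last dusk side product reading, 0.7%, west gives a share of about 3.19%. Against the highest dusk reading, 1.1%, south gives about 90.7%.

The weak link is that borrowed closed-flask reading. Side product at 3.00 h reads 0.8% in dusk and 1.4% in noon, which suggests second order, and at 12.0 h target and side product together make 0.900% of the dusk charge, so the remainder of that charge stands in forms these readings do not show. The tank south is fed fresh starting material, which may meet those forms there, so I take my south figure as an estimate that may run high, and I choose south.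

The forecast chooses south, with 0.2% for west, below my west figure, and 97.2% for south, above my south figure, and says of the side product that “its timing fits two target molecules combining”.

The flask gives south, with 1.97% for west and 41.3% for south.

    starting material + intermediate B → side product (k = 3.80 × 10⁻⁴ M⁻¹ s⁻¹)
    target → intermediate A (k = 1.20 × 10⁻⁴ s⁻¹)
    intermediate A ⇌ intermediate B (K = 0.340, k = 4.20 × 10⁻⁵ s⁻¹)
    starting material → target (k = 2.80 × 10⁻⁴ s⁻¹)
    starting material → intermediate A (k = 9.00 × 10⁻⁵ s⁻¹)

South holds 7.18% target, under the estimate, and its share implies 10.2% side product. In west at 20 h intermediate A stands at 73.9% and intermediate B at 25.1%, a ratio of 0.340, close to their equilibrium constant 0.34, but the share in west is still moving. Ten times the time gives the target about 108 further half-lives by the carried constant, and the west share falls from 1.97% to 0% at 200 h.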